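The route rests on disconnecting the C1–C14 bond of the 14-membered carbocycle, the bond between the methylene-bearing sp2 carbon (C1) and the carbinol carbon (C14). An intramolecular Nozaki–Hiyama–Kishi coupling of an enol triflate with an aldehyde should close this ring as the final skeletal event, creating the 2-methylene-1-ol unit and the C14 stereocentre in one operation. Its precursor is the complete oxane (ring O–C15–C8–C9–C10–C11, three stereocentres and the acetate in place) carrying two open arms. The oxane is carved from (R)-carvone through a bridged 2-oxabicyclo[2.2.2]octene that is opened by strain-releasing ethenolysis.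

Key step: step 13

Remark (atom labels): C1 is the methylene-bearing ring carbon and the carbocycle is counted C1–C14 through C4=C5 (methyl on C5), C8 (ring-fusion CH), C10 (acetoxy), C11 (quaternary, oxygen-bearing) and C14 (carbinol); C15 is the CMe2 carbon, so the oxane is O–C15–C8–C9–C10–C11.

Step 1
Reactants: 1 (R)-carvone
Product: 2 (5R)-5-(2-hydroxypropan-2-yl)-2-methylcyclohex-2-en-1-one
Conditions: 50% aq. H2SO4, 0 °C to rt
Reagents that add atoms: water, O
Why: Acid-catalysed Markovnikov hydration protonates only the electron-rich isopropenyl group (the enone double bond is deactivated), water captures the tertiary cation to give the future C15–O bond, and the stereocentre (future C8) is not touched.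

Step 2
Reactants: 2 (5R)-5-(2-hydroxypropan-2-yl)-2-methylcyclohex-2-en-1-one
Product: 3 (1R,5R)-5-(2-hydroxypropan-2-yl)-2-methylcyclohex-2-en-1-ol
Conditions: NaBH4, CeCl3·7H2O, MeOH, 0 °C
Reagents that add atoms: none
Why: Luche 1,2-reduction, in which hydride adds on the axial trajectory of the half-chair with the side chain equatorial, should give the alcohol cis to the side chain (1R), which becomes the C10 oxygen centre, without conjugate reduction.

Step 3
Reactants: 3 (1R,5R)-5-(2-hydroxypropan-2-yl)-2-methylcyclohex-2-en-1-ol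
Product: 4 (1R,4S,6R,7R)-1,3,3-trimethyl-7-(phenylselanyl)-2-oxabicyclo[2.2.2]octan-6-ol
Conditions: PhSeCl, pyridine, CH2Cl2, −78 to 0 °C
Reagents that add atoms: phenylselenyl chloride, Cl[Se]c1ccccc1
Why: Phenylselenoetherification, in which the seleniranium ion formed on the alkene face anti to both oxygen substituents is opened at the tertiary carbon (Markovnikov) by the tertiary hydroxyl through a boat, closes the oxane as a 2-oxabicyclo[2.2.2]octane, so that C11 is fixed by the bridge (the C–O bond can only form on the face that carries the C8 side chain) and selenium ends up anti to the new C–O bond.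

Step 4
Reactants: 4 (1R,4S,6R,7R)-1,3,3-trimethyl-7-(phenylselanyl)-2-oxabicyclo[2.2.2]octan-6-ol
Product: 6 (1S,4S,6R)-1,3,3-trimethyl-2-oxabicyclo[2.2.2]oct-7-en-6-ol, via selenoxide 5 (not isolated)
Conditions: 30% aq. H2O2, pyridine, CH2Cl2, 0 °C to rt
Reagents that add atoms: none
Why: Selenide oxidation and selenoxide syn-elimination should be regiospecific because the only β-hydrogens sit on C7 (C11 is fully substituted) and the eclipsed bicyclic frame holds one of them syn-periplanar to the selenoxide, giving the strained C7=C12 alkene.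

Step 5
Reactants: 6 (1S,4S,6R)-1,3,3-trimethyl-2-oxabicyclo[2.2.2]oct-7-en-6-ol
Product: 7 (1S,4S,6R)-1,3,3-trimethyl-2-oxabicyclo[2.2.2]oct-7-en-6-yl acetate
Conditions: Ac2O, pyridine, DMAP (cat.), CH2Cl2, rt
Reagents that add atoms: acetic anhydride, CC(=O)OC(C)=O
Why: DMAP-catalysed acylation of the only hydroxyl group installs the C10 acetate of the target and touches no stereocentre.

Step 6
Reactants: 7 (1S,4S,6R)-1,3,3-trimethyl-2-oxabicyclo[2.2.2]oct-7-en-6-yl acetate
Product: 8 (2S,3R,5S)-2,5-diethenyl-2,6,6-trimethyloxan-3-yl acetate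
Conditions: ethylene (5 bar), second-generation Grubbs catalyst RuCl2(=CHPh)(PCy3)(H2IMes) (5 mol %), toluene, 50 °C
Reagents that add atoms: ethylene, C=C
Why: Ring-opening cross-metathesis with ethylene is driven by release of the bicyclo[2.2.2]octene strain and cleaves C7=C12 into two vinyl groups (adding C6 and C13), and since C7 and C12 stay attached to C8 and C11 the cis relation of the two arms on the oxane is inherited from the bridge.

Step 7
Reactants: 9 but-2-yn-1-ol
Product: 11 (E)-3-iodobut-2-en-1-ol, via alkenylzirconium alkoxide 10 (not isolated)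
Conditions: Cp2Zr(H)Cl (2.2 equiv), THF, rt; then I2, 0 °C
Reagents that add atoms: iodine, II
Why: Hydrozirconation–iodination, in which the first equivalent of hydride forms the zirconium alkoxide and the second adds syn across the alkyne with zirconium on the methyl-bearing carbon remote from oxygen, should give the E iodide after iodinolysis with retention.

Step 8
Reactants: 11 (E)-3-iodobut-2-en-1-ol
Product: 12 (E)-1-bromo-3-iodobut-2-ene
Conditions: CBr4, PPh3, CH2Cl2, 0 °C
Reagents that add atoms: carbon tetrabromide, BrC(Br)(Br)Br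
Why: Appel bromination converts the primary allylic alcohol into the bromide under neutral conditions that leave the alkenyl iodide and its geometry intact.

Step 9
Reactants: 12 (E)-1-bromo-3-iodobut-2-ene
Product: 14 (5E)-6-iodohept-5-en-2-one, via alkylated diketone 13 (not isolated)
Conditions: pentane-2,4-dione, K2CO3, EtOH, reflux
Reagents that add atoms: pentane-2,4-dione, CC(=O)CC(C)=O
Why: C-Alkylation of acetylacetone by the allylic bromide followed by retro-Claisen deacetylation in hot ethanolic carbonate should deliver the methyl ketone directly, the alkenyl iodide being inert to these conditions.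

Step 10
Reactants: 8 (2S,3R,5S)-2,5-diethenyl-2,6,6-trimethyloxan-3-yl acetate; 14 (5E)-6-iodohept-5-en-2-one
Product: 16 (2S,3R,5R)-2-ethenyl-2,6,6-trimethyl-5-[(3E)-3-methyl-7-oxooct-3-en-1-yl]oxan-3-yl acetate, via alkylborane 15 (not isolated)
Conditions: 9-BBN (1.05 equiv), THF, 0 °C to rt; then 14, PdCl2(dppf) (5 mol %), AsPh3, Cs2CO3, DMF/H2O, rt
Reagents that add atoms: none
Why: Anti-Markovnikov hydroboration followed by B-alkyl Suzuki–Miyaura coupling should join C5 to C6 with retention of the E geometry, 9-BBN selecting the C8 vinyl group because the C11 vinyl group sits on a fully substituted, oxygen-bearing carbon next to the acetoxy carbon and is sterically and inductively deactivated.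

Step 11
Reactants: 16 (2S,3R,5R)-2-ethenyl-2,6,6-trimethyl-5-[(3E)-3-methyl-7-oxooct-3-en-1-yl]oxan-3-yl acetate
Product: 18 (2S,3R,5R)-2-ethenyl-2,6,6-trimethyl-5-[(3E)-3-methyl-7-(trifluoromethanesulfonyloxy)octa-3,7-dien-1-yl]oxan-3-yl acetate, via potassium enolate 17 (not isolated)
Conditions: KN(SiMe3)2 (1.05 equiv), THF, −78 °C; then PhNTf2, −78 to 0 °C
Reagents that add atoms: N-phenylbis(trifluoromethanesulfonimide), O=S(=O)(N(c1ccccc1)S(=O)(=O)C(F)(F)F)C(F)(F)F
Why: Kinetic deprotonation of the methyl ketone at its methyl group by the hindered amide base and O-sulfonylation of the enolate (enol triflate formation) should give the 2-triflyloxy-1-alkene, the less acidic acetate being left alone with one equivalent of base.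

Step 12
Reactants: 18 (2S,3R,5R)-2-ethenyl-2,6,6-trimethyl-5-[(3E)-3-methyl-7-(trifluoromethanesulfonyloxy)octa-3,7-dien-1-yl]oxan-3-yl acetate
Product: 19 (2S,3R,5R)-2,6,6-trimethyl-5-[(3E)-3-methyl-7-(trifluoromethanesulfonyloxy)octa-3,7-dien-1-yl]-2-(3-oxopropyl)oxan-3-yl acetate
Conditions: Rh(acac)(CO)2 (2 mol %), Xantphos (4 mol %), CO/H2 (1:1, 10 bar), toluene, 60 °C
Reagents that add atoms: carbon monoxide, [C-]#[O+]
Why: Rhodium-catalysed hydroformylation with a wide-bite-angle diphosphine should introduce C14 as the aldehyde in one step, because the vinyl group on the fully substituted C11 can only give the linear aldehyde and cannot isomerise, while the trisubstituted alkene and the triflate-bearing 1,1-disubstituted alkene react far more slowly.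

Step 13
Reactants: 19 (2S,3R,5R)-2,6,6-trimethyl-5-[(3E)-3-methyl-7-(trifluoromethanesulfonyloxy)octa-3,7-dien-1-yl]-2-(3-oxopropyl)oxan-3-yl acetate
Product: 22 target CNP0202897.1 (8R,10R,11S,14R; 4E), via alkenylchromium 20 (not isolated), via chromium alkoxide 21 (not isolated)
Conditions: CrCl2 (8 equiv), NiCl2 (cat.), valinol-derived N-[2-(4-isopropyl-4,5-dihydrooxazol-2-yl)-6-methylphenyl]methanesulfonamide ligand (antipode chosen for Si-face addition), Et3N, THF, rt, 2 mM, slow addition of 19; aq. work-up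
Reagents that add atoms: none
Why: CrCl2 reduces NiCl2 to zerovalent nickel, which inserts into the C1–O bond of the enol triflate; transmetalation gives the alkenylchromium 20 (trivalent chromium), which adds to the C14 aldehyde to give alkoxide 21 and, after work-up, 22. The closest known reaction type is the Nozaki–Hiyama–Kishi macrocyclisation of alkenyl triflates or iodides onto aldehydes. The 14-membered carbocycle closes by 14-exo-trig addition of C1 to C14=O, and because the oxane already exists the second 14-membered circuit through the ring oxygen closes in the same event. The C14 stereocentre is controlled by the chiral sulfonamide–oxazoline ligand on chromium, whose antipode is chosen to deliver the alkenyl group to the Si face of the aldehyde (14R), the remote oxane stereocentres acting only through the conformation of the tether. The step needs chemoselectivity for the aldehyde over the acetate, which the weakly nucleophilic organochromium secures, and ring closure over oligomerisation, which slow addition at 2 mM secures; the 1,1-disubstituted alkene has no geometry to lose. The feature exploited is the 2-methylene-1-ol unit C1(=CH2)–C14(OH) of the carbocycle, the exact retron of an alkenylmetal–aldehyde addition.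

Compound list
1 | (R)-carvone, (5R)-2-methyl-5-(prop-1-en-2-yl)cyclohex-2-en-1-one | CC1=CC[C@H](CC1=O)C(C)=C | starting material
2 | (5R)-5-(2-hydroxypropan-2-yl)-2-methylcyclohex-2-en-1-one | CC1=CC[C@H](CC1=O)C(C)(C)O | intermediate
3 | (1R,5R)-5-(2-hydroxypropan-2-yl)-2-methylcyclohex-2-en-1-ol (hydroxyl cis to the side chain) | CC1=CC[C@H](C[C@H]1O)C(C)(C)O | intermediate
4 | (1R,4S,6R,7R)-1,3,3-trimethyl-7-(phenylselanyl)-2-oxabicyclo[2.2.2]octan-6-ol | C1[C@@H]2C[C@@H](O)[C@](C)([C@@H]1[Se]c1ccccc1)OC2(C)C | intermediate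
5 | selenoxide of 4 (configuration at selenium undefined) | C1[C@@H]2C[C@@H](O)[C@](C)([C@@H]1[Se](=O)c1ccccc1)OC2(C)C | intermediate
6 | (1S,4S,6R)-1,3,3-trimethyl-2-oxabicyclo[2.2.2]oct-7-en-6-ol | C[C@]12C=C[C@H](C[C@H]1O)C(C)(C)O2 | intermediate
7 | (1S,4S,6R)-1,3,3-trimethyl-2-oxabicyclo[2.2.2]oct-7-en-6-yl acetate | C[C@]12C=C[C@H](C[C@H]1OC(C)=O)C(C)(C)O2 | intermediate
8 | (2S,3R,5S)-2,5-diethenyl-2,6,6-trimethyloxan-3-yl acetate | C=C[C@@H]1C[C@@H](OC(C)=O)[C@](C)(C=C)OC1(C)C | intermediate
9 | but-2-yn-1-ol | CC#CCO | starting material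
10 | (E)-3-(chlorozirconocenyl)but-2-en-1-yl zirconocene chloride alkoxide (cyclopentadienyl rings drawn σ-bonded) | C/C(=C\CO[Zr](Cl)(C1C=CC=C1)C1C=CC=C1)[Zr](Cl)(C1C=CC=C1)C1C=CC=C1 | intermediate
11 | (E)-3-iodobut-2-en-1-ol | C/C(I)=C\CO | intermediate
12 | (E)-1-bromo-3-iodobut-2-ene | C/C(I)=C\CBr | intermediate
13 | 3-[(2E)-3-iodobut-2-en-1-yl]pentane-2,4-dione | C/C(I)=C\CC(C(C)=O)C(C)=O | intermediate
14 | (5E)-6-iodohept-5-en-2-one | C/C(I)=C\CCC(C)=O | intermediate
15 | B-alkyl-9-BBN adduct of 8 at the C8 vinyl group | C1CCC2CCCC1B2CC[C@@H]1C[C@@H](OC(C)=O)[C@](C)(C=C)OC1(C)C | intermediate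
16 | (2S,3R,5R)-2-ethenyl-2,6,6-trimethyl-5-[(3E)-3-methyl-7-oxooct-3-en-1-yl]oxan-3-yl acetate | CC(=O)CC/C=C(\C)CC[C@@H]1C[C@@H](OC(C)=O)[C@](C)(C=C)OC1(C)C | intermediate
17 | potassium enolate of 16 (terminal) | [K+].[O-]C(=C)CC/C=C(\C)CC[C@@H]1C[C@@H](OC(C)=O)[C@](C)(C=C)OC1(C)C | intermediate
18 | (2S,3R,5R)-2-ethenyl-2,6,6-trimethyl-5-[(3E)-3-methyl-7-(trifluoromethanesulfonyloxy)octa-3,7-dien-1-yl]oxan-3-yl acetate | C=C(OS(=O)(=O)C(F)(F)F)CC/C=C(\C)CC[C@@H]1C[C@@H](OC(C)=O)[C@](C)(C=C)OC1(C)C | intermediate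
19 | (2S,3R,5R)-2,6,6-trimethyl-5-[(3E)-3-methyl-7-(trifluoromethanesulfonyloxy)octa-3,7-dien-1-yl]-2-(3-oxopropyl)oxan-3-yl acetate | C=C(OS(=O)(=O)C(F)(F)F)CC/C=C(\C)CC[C@@H]1C[C@@H](OC(C)=O)[C@](C)(CCC=O)OC1(C)C | intermediate
20 | alkenylchromium dichloride from 19 (chromium at C1; sulfonamide ligand not drawn) | C=C([Cr](Cl)Cl)CC/C=C(\C)CC[C@@H]1C[C@@H](OC(C)=O)[C@](C)(CCC=O)OC1(C)C | intermediate
21 | chromium alkoxide of 22 (sulfonamide ligand not drawn) | C=C1CC/C=C(\C)CC[C@@H]2C[C@@H](OC(C)=O)[C@](C)(CC[C@H]1O[Cr](Cl)Cl)OC2(C)C | intermediate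
22 | CNP0202897.1: 14-membered carbocycle bridged by the 2,2,6-trimethyloxane, C1 exocyclic methylene, (4E)-alkene, C10 acetate, C14 hydroxyl, 8R,10R,11S,14R | C=C1CC/C=C(\C)CC[C@@H]2C[C@@H](OC(C)=O)[C@](C)(CC[C@H]1O)OC2(C)C | target

Total step count: 13. Longest linear sequence: 10 steps (steps 1–6 and 10–13); the three-step branch (steps 7–9) joins at step 10.

Steps most likely to fail

Step 13. The chromium-bound ligand may not override the conformational preference of the macrocyclic transition state, so that addition to the C14 aldehyde occurs with poor facial selectivity. Fallback: the stereocentre would be set after ring closure instead of during it. Setting out from 19, ring closure with CrCl2 and NiCl2 (cat.) without ligand in DMSO–THF would be accepted as a mixture of 22 and its 14S epimer F1. The mixture would be oxidised with Dess–Martin periodinane to the macrocyclic α-methylene ketone F2. Corey–Bakshi–Shibata reduction ((S)-2-methyl-CBS-oxazaborolidine, catecholborane, toluene, −78 °C; the alkenyl group acts as the large substituent) should then come back to 22.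

Step 10. Hydroboration may not discriminate well enough between the two vinyl groups of 8, so that the borane is also placed on the C11 arm. Fallback: the two arms would be introduced one at a time, with no divinyl intermediate, setting out from 3 and coming back at 19.
- Selective acetylation of the secondary hydroxyl (Ac2O, pyridine) gives monoacetate F3, and silylation of the tertiary hydroxyl (Et3SiOTf, 2,6-lutidine) gives silyl ether F4.
- Ozonolysis of the ring alkene (O3, CH2Cl2, −78 °C; PPh3) opens the carbocycle to keto aldehyde F5, in which C6 is already attached to C7.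
- Chemoselective reduction of the aldehyde (NaBH(OAc)3) gives hydroxy ketone F6, and Appel iodination (I2, PPh3, imidazole) gives iodo ketone F7.
- Allyltrimethylsilane with Me3SiOTf (CH2Cl2, −78 °C) closes the oxane by silyl-mediated ketalisation and Sakurai-type allylation at C11, trans to the participating C10 acetate and cis to the C8 arm, giving allyl oxane F8.
- Zinc insertion (Zn, LiCl, THF) gives alkylzinc iodide F9, and Negishi coupling with 14 (PdCl2(dppf)) gives allyl ketone F10.
- Enol triflate formation as in step 11 gives triflate F11; hydroboration–oxidation of the allyl group (9-BBN; H2O2, NaOAc) gives primary alcohol F12; Dess–Martin oxidation returns to 19.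

Step 12. The rhodium hydride may also engage the triflate-bearing alkene or reduce the alkenyl triflate, so that chemoselectivity for the C11 vinyl group is lost. Fallback: C14 would be added by stepwise homologation instead of carbonylation. Setting out from 18, hydroboration–oxidation of the remaining vinyl group (9-BBN; H2O2, NaOAc) gives two-carbon alcohol F13, and Dess–Martin oxidation gives aldehyde F14. Wittig methoxymethylenation (Ph3P=CHOMe, THF, −78 to 0 °C) gives enol ether F15, and mild acid hydrolysis (aq. HCl, THF) comes back to 19.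

Further compounds
F1 | step 13 | 14S epimer of 22 | C=C1CC/C=C(\C)CC[C@@H]2C[C@@H](OC(C)=O)[C@](C)(CC[C@@H]1O)OC2(C)C
F2 | step 13 | macrocyclic α-methylene ketone (C14 ketone of 22) | C=C1CC/C=C(\C)CC[C@@H]2C[C@@H](OC(C)=O)[C@](C)(CCC1=O)OC2(C)C
F3 | step 10 | (1R,5R)-5-(2-hydroxypropan-2-yl)-2-methylcyclohex-2-en-1-yl acetate | CC1=CC[C@H](C[C@H]1OC(C)=O)C(C)(C)O
F4 | step 10 | (1R,5R)-2-methyl-5-[2-(triethylsilyloxy)propan-2-yl]cyclohex-2-en-1-yl acetate | CC1=CC[C@H](C[C@H]1OC(C)=O)C(C)(C)O[Si](CC)(CC)CC
F5 | step 10 | (3S,5R)-5-acetoxy-6-oxo-3-[2-(triethylsilyloxy)propan-2-yl]heptanal | CC(=O)[C@H](OC(C)=O)C[C@@H](CC=O)C(C)(C)O[Si](CC)(CC)CC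
F6 | step 10 | (3R,5R)-7-hydroxy-2-oxo-5-[2-(triethylsilyloxy)propan-2-yl]heptan-3-yl acetate | CC(=O)[C@H](OC(C)=O)C[C@@H](CCO)C(C)(C)O[Si](CC)(CC)CC
F7 | step 10 | (3R,5S)-7-iodo-2-oxo-5-[2-(triethylsilyloxy)propan-2-yl]heptan-3-yl acetate | CC(=O)[C@H](OC(C)=O)C[C@@H](CCI)C(C)(C)O[Si](CC)(CC)CC
F8 | step 10 | (2S,3R,5S)-5-(2-iodoethyl)-2,6,6-trimethyl-2-(prop-2-en-1-yl)oxan-3-yl acetate | ICC[C@@H]1C[C@@H](OC(C)=O)[C@](C)(CC=C)OC1(C)C
F9 | step 10 | alkylzinc iodide from F8 | I[Zn]CC[C@@H]1C[C@@H](OC(C)=O)[C@](C)(CC=C)OC1(C)C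
F10 | step 10 | (2S,3R,5R)-2,6,6-trimethyl-5-[(3E)-3-methyl-7-oxooct-3-en-1-yl]-2-(prop-2-en-1-yl)oxan-3-yl acetate | CC(=O)CC/C=C(\C)CC[C@@H]1C[C@@H](OC(C)=O)[C@](C)(CC=C)OC1(C)C
F11 | step 10 | (2S,3R,5R)-2,6,6-trimethyl-5-[(3E)-3-methyl-7-(trifluoromethanesulfonyloxy)octa-3,7-dien-1-yl]-2-(prop-2-en-1-yl)oxan-3-yl acetate | C=C(OS(=O)(=O)C(F)(F)F)CC/C=C(\C)CC[C@@H]1C[C@@H](OC(C)=O)[C@](C)(CC=C)OC1(C)C
F12 | step 10 | (2S,3R,5R)-2-(3-hydroxypropyl)-2,6,6-trimethyl-5-[(3E)-3-methyl-7-(trifluoromethanesulfonyloxy)octa-3,7-dien-1-yl]oxan-3-yl acetate | C=C(OS(=O)(=O)C(F)(F)F)CC/C=C(\C)CC[C@@H]1C[C@@H](OC(C)=O)[C@](C)(CCCO)OC1(C)C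
F13 | step 12 | (2S,3R,5R)-2-(2-hydroxyethyl)-2,6,6-trimethyl-5-[(3E)-3-methyl-7-(trifluoromethanesulfonyloxy)octa-3,7-dien-1-yl]oxan-3-yl acetate | C=C(OS(=O)(=O)C(F)(F)F)CC/C=C(\C)CC[C@@H]1C[C@@H](OC(C)=O)[C@](C)(CCO)OC1(C)C
F14 | step 12 | (2S,3R,5R)-2,6,6-trimethyl-5-[(3E)-3-methyl-7-(trifluoromethanesulfonyloxy)octa-3,7-dien-1-yl]-2-(2-oxoethyl)oxan-3-yl acetate | C=C(OS(=O)(=O)C(F)(F)F)CC/C=C(\C)CC[C@@H]1C[C@@H](OC(C)=O)[C@](C)(CC=O)OC1(C)C
F15 | step 12 | methyl enol ether from F14 (mixture of alkene isomers), 2-(3-methoxyprop-2-en-1-yl) analogue of 19 | C=C(OS(=O)(=O)C(F)(F)F)CC/C=C(\C)CC[C@@H]1C[C@@H](OC(C)=O)[C@](C)(CC=COC)OC1(C)C
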